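## Analysis of the target

The target is a flavan: a pyran ring (O1, C2, C3, C4, C4a, C8a) fused to ring A (C4a, C5, C6, C7, C8, C8a) and carrying ring B on C2. Ring A is an acylphloroglucinol with hydroxyls on C5 and C7, the 3-methylbutanoyl group on C6 and hydrogen on C8; its third oxygen is O1. Ring B is a fully substituted 2,4,6-trihydroxybenzene-1,3-dicarbaldehyde bound through C1′. The two stereocentres are neighbours, C2 (R, ring B) and C3 (S, isopropyl), and the two substituents are trans, both equatorial in the half-chair. C2 is a benzylic ether carbon next to an electron-rich ring and can ionise, so under equilibrating conditions its configuration follows that of C3. C3 bears only hydrogen and three carbon groups and lies next to the plain methylene C4, so no heteroatom or carbonyl is at hand to direct its formation. Two aldehydes, an aryl ketone and five acidic, oxidisable phenols must be masked against organometallic reagents, and the C2–C1′ bond joins a stereocentre to a hexasubstituted ring. The strategy rests on C3: its four substituents (H, isopropyl, C4, C2) allow it to be inserted as one carbon between boron and the benzylic C4, alkylated on boron under reagent control, and then extended from boron to C2.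

## Retrosynthetic reasoning

**27 to 26.** The five phenols are traced back to methyl ethers. Each lies ortho to a carbonyl group, which assists Lewis-acid cleavage, and methyl ethers are the masks that survive the organolithium and boron chemistry upstream. The forward step must cleave all five without opening the pyran ring.

**26 to 25.** The C6 ketone is traced back to an alkyne whose ring-bound carbon becomes the carbonyl carbon. A ketone could not pass through the carbenoid and Grignard steps; a disubstituted alkyne can. The forward hydration must be Markovnikov with respect to ring A, which the three oxygen donors on that ring secure.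

**25 to 24.** The O1–C2 bond is cut. The C8a oxygen is stored as a MOM ether, C2 becomes a benzylic carbinol, and the formyl groups of ring B become dioxolanes. This bond is chosen because C2 can ionise: acid should remove the three acid-labile masks and close the ring in one operation. The 2,3-trans outcome is favoured kinetically, thermodynamically, and by invertive displacement of the (S)-carbinol alike.

**24 to 23, then to 16, 12 and 20.** The C2–O bond comes from a C2–B bond with retention. C2 itself is a one-carbon unit from 12, inserted between C3 and boron, and the C2–C1′ bond is formed by migration of ring B from boron to C2. This uses the boron that the key step leaves on C3, so no functional-group change is needed between the two stereocentres. The forward step must transfer a very hindered aryl group, and that is the main risk after the key step.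

**16 to 11, 12 and 13 (key disconnection).** Both C3–C4 and C3–isopropyl are cut. C3 comes from 12 via 14, the benzylic C4 migrates from boron to it, and isopropyl is delivered from 13 through boron with inversion. The diol on boron is the only stereocontrol element needed, and C3 never carries an acidic hydrogen afterwards.

**11 to 6 and 9.** The C4–C4a bond is cut. Ring A is metalated at the position between the MOM ether and a methoxy group (the two such positions in 6 are equivalent) and the aryl group is transferred to the methylene carbon of 9. This puts the chiral diol on boron in the same step; 9 comes from diol 7 in one operation.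

**6 to 4 and 5, 4 to 3, 3 to 1.** The aryl–alkyne bond is made by Sonogashira coupling. The phenol oxygen para to bromine is introduced by sterically governed C–H borylation and oxidation of 1. Electrophilic halogenation of a 3,5-dialkoxyphenol would be expected to favour the positions next to the hydroxyl and not the one between the two alkoxy groups, so that route to 3 is avoided.

**20 to 19, 18 and 17.** Ring B is built from 17 by double formylation, bromination of the last free position and acetal formation. The formyl groups must be in place before coupling, because late formylation could not distinguish ring B from C8 of ring A.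

## Alternatives that were turned down

**Alternative 1:** The O1–C2 bond and the C3–H bond are disconnected, leading to the achiral E-styrene phenol A2. In the forward step a confined chiral Brønsted acid would protonate C3 and the C8a phenol would capture C2, giving the pentamethyl ether A1 (the same structure as 26) with both stereocentres set at once.
- For it: A2 contains no stereocentre and is quickly assembled, and the key step is catalytic. On step economy this alternative is clearly stronger than the chosen route.
- Against it: the catalyst would have to distinguish the two faces of an alkene carbon whose substituents are isopropyl and an arylmethyl group, with no binding element near C3. The alkene is conjugated to a ring carrying two formyl groups and is a poor base, while three carbonyl oxygens compete for the acid. The cyclisation is also reversible through the C2 cation, and loss of the C3 proton from that cation would erase the stereocentre.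
- Comparison: the chosen route is longer but sets C3 with a stoichiometric, well-modelled director and leaves it without any pathway for erosion.

**Alternative 2:** The O1–C8a and C4–C4a bonds are disconnected. Fluoride would generate the ring-A aryne from silyl triflate A5, the caesium alkoxide of the anti-aldol ester A4 would add at C8a, and the resulting C4a anion would attack the ester to give flavanone A3.
- For it: aldol chemistry sets C2 and C3 together by well-developed methods, and the annulation is convergent. On convergence it is as strong as or stronger than the chosen route.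
- Against it: the alkoxide of A4 is a hindered β-hydroxy ester anion prone to retro-aldol cleavage under the basic conditions. In A3 the C3 hydrogen is α to the C4 ketone, and ring opening to the achiral hydroxychalcone would scramble both centres. The C4 carbonyl, flanked by the C5 methoxy group, must then be removed in at least two further steps in the presence of the alkyne. A5 is a pentasubstituted arene that needs its own multistep preparation.
- Comparison: the chosen route never places an acidic hydrogen on C3 and needs no deoxygenation, so C4 arrives as a methylene.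

**Alternative 3:** The C2–C1′ and O1–C2 bonds are disconnected. The chroman-2-ol A7, a masked aldehyde with C3 already set, would condense with 2,4-diformylphloroglucinol A8; the ring-B quinone methide so formed would be captured by the C8a phenol to give the dimethyl ether A6.
- For it: ring B is used unprotected and no organometallic reagent is needed for the C2–C1′ bond. Only two methyl ethers remain to be cleaved, so on protecting-group economy this alternative is stronger.
- Against it: in the open form of A7 the C3 hydrogen is α to an aldehyde, and dehydration of the lactol to the enol ether would destroy C3 outright. A8 tends to react twice with aldehydes. The disconnection also leaves open how C3 is made in the first place.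
- Comparison: the chosen route answers the C3 question directly and keeps C3 configurationally inert, at the price of a hindered aryl transfer to C2.

Key step: step 6

Assumption: the sense of induction of the (S,S)-diol is taken from the accepted model for homologation of twofold-symmetric diol boronates with 14 ((R,R)-esters give (αS)-chlorides for simple groups). This places 11 on the path to the (1R)-chloride 15 and the (S)-boronate 16; if the sense proved opposite, diol 7 would be replaced by its enantiomer and nothing else would change.

## Route

Step 1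
Reactants: 1 2-bromo-1,3-dimethoxybenzene
Product: 3 4-bromo-3,5-dimethoxyphenol, via arylboronate 2 (not isolated)
Conditions: B2pin2, [Ir(OMe)(cod)]2 (cat.), 4,4′-di-tert-butyl-2,2′-bipyridine, THF, 80 °C; then KHSO5 (as 2KHSO5·KHSO4·K2SO4), acetone/H2O, rt
Reagents that add atoms: potassium peroxymonosulfate [K+].[O-]S(=O)(=O)OO
Why: Iridium-catalysed C–H borylation is governed by sterics and should occur only at C5, the one C–H bond without an ortho substituent; oxidation of the C–B bond in the same flask then places the hydroxyl para to bromine, a pattern that electrophilic bromination of a 3,5-dialkoxyphenol cannot be relied on to give.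

Step 2
Reactants: 3 4-bromo-3,5-dimethoxyphenol
Product: 4 2-bromo-1,3-dimethoxy-5-(methoxymethoxy)benzene
Conditions: MOMCl, i-Pr2NEt, CH2Cl2, 0 °C to rt
Reagents that add atoms: chloromethyl methyl ether COCCl
Why: O-alkylation of the phenol; the MOM ether is inert to organolithium and Grignard reagents, directs the later ortho-metalation, and marks the one oxygen that becomes O1.

Step 3
Reactants: 4 2-bromo-1,3-dimethoxy-5-(methoxymethoxy)benzene; 5 3-methylbut-1-yne
Product: 6 1,3-dimethoxy-5-(methoxymethoxy)-2-(3-methylbut-1-yn-1-yl)benzene
Conditions: PdCl2(MeCN)2 (cat.), 2-dicyclohexylphosphino-2′,4′,6′-triisopropylbiphenyl (XPhos), Cs2CO3, MeCN, 80 °C, sealed tube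
Reagents that add atoms: none
Why: Copper-free Sonogashira coupling; a bulky, electron-rich biarylphosphine on zerovalent palladium is chosen because the bromide is electron-rich and flanked by two methoxy groups. The alkyne is the masked 3-methylbutanoyl group.

Step 4
Reactants: 7 (1S,2S)-1,2-dicyclohexylethane-1,2-diol
Product: 9 (4S,5S)-2-(bromomethyl)-4,5-dicyclohexyl-1,3,2-dioxaborolane, via diisopropyl (bromomethyl)boronate 8 (not isolated)
Conditions: CH2Br2, B(OiPr)3, n-BuLi, THF, −78 °C; MeSO3H; then 7, Et2O, rt
Reagents that add atoms: dibromomethane BrCBr; triisopropyl borate CC(C)OB(OC(C)C)OC(C)C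
Why: Bromine–lithium exchange gives (bromomethyl)lithium, which is trapped in situ by the borate; acidification and ester exchange with the chelating diol give the chiral (bromomethyl)boronate, and the diol stereocentres are not touched.

Step 5
Reactants: 6 1,3-dimethoxy-5-(methoxymethoxy)-2-(3-methylbut-1-yn-1-yl)benzene; 9 (4S,5S)-2-(bromomethyl)-4,5-dicyclohexyl-1,3,2-dioxaborolane
Product: 11 (4S,5S)-4,5-dicyclohexyl-2-{[2,4-dimethoxy-6-(methoxymethoxy)-3-(3-methylbut-1-yn-1-yl)phenyl]methyl}-1,3,2-dioxaborolane, via aryllithium 10 (not isolated)
Conditions: n-BuLi, THF, −20 to 0 °C; then 9, −78 °C to rt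
Reagents that add atoms: none
Why: Directed ortho-metalation takes place between the MOM ether and a methoxy group (both such positions are equivalent); the aryllithium adds to boron of 9 and the aryl group migrates to the methylene carbon with loss of bromide (borate homologation with a (halomethyl)boronic ester). This forms C4–C4a and delivers the benzylboronate with the chiral diol already on boron.

Step 6
Reactants: 11 (4S,5S)-4,5-dicyclohexyl-2-{[2,4-dimethoxy-6-(methoxymethoxy)-3-(3-methylbut-1-yn-1-yl)phenyl]methyl}-1,3,2-dioxaborolane; 12 dichloromethane; 13 isopropylmagnesium bromide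
Product: 16 (4S,5S)-4,5-dicyclohexyl-2-[(2S)-1-[2,4-dimethoxy-6-(methoxymethoxy)-3-(3-methylbut-1-yn-1-yl)phenyl]-3-methylbutan-2-yl]-1,3,2-dioxaborolane, via (dichloromethyl)lithium 14 (not isolated), via chloro boronate 15 (not isolated)
Conditions: 12, n-BuLi, THF, −100 °C; 11; ZnCl2, −100 °C to rt; then 13, −78 °C to rt
Reagents that add atoms: none
Why: Matteson homologation: 14 adds to boron of 11, and ZnCl2 promotes 1,2-migration of the benzylic C4 to the carbenoid carbon with loss of one of its two diastereotopic chlorides, forming C3–C4 and giving chloro boronate 15. Reagent 13 then forms a second borate, and isopropyl migrates from boron to carbon with inversion, expelling the remaining chloride and forming the C3–isopropyl bond. The closest known reaction type is the ZnCl2-promoted chain extension of chiral diol boronic esters with LiCHCl2 followed by Grignard displacement, which is established for benzylboronates. No ring is closed. The one new stereocentre, C3, is controlled by the twofold-symmetric (S,S)-diol on boron, which decides which chloride leaves in the first shift; the second shift is stereospecific, so the (1R)-chloride is translated into the (S)-boronate. The step needs high selection in the first shift and clean inversion without chloride-induced epimerisation of 15 in the second; ZnCl2 binds free chloride, and C3 has no acidic hydrogen once formed. Chemoselectivity rests on the alkyne, which unlike the ketone it stands for is inert to 14 and 13, and on the methyl and MOM ethers, which tolerate both.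

Step 7
Reactants: 17 1,3,5-trimethoxybenzene
Product: 18 2,4,6-trimethoxybenzene-1,3-dicarbaldehyde
Conditions: Cl2CHOMe (excess), TiCl4, CH2Cl2, −10 °C to rt; then H2O
Reagents that add atoms: dichloromethyl methyl ether COC(Cl)Cl; water O
Why: Rieche formylation (Friedel–Crafts attack on the TiCl4-activated chloro(methoxy)carbenium ion, hydrolysis on work-up); two of the three equivalent positions react and the third is shut down by two TiCl4-complexed formyl groups.

Step 8
Reactants: 18 2,4,6-trimethoxybenzene-1,3-dicarbaldehyde
Product: 19 5-bromo-2,4,6-trimethoxybenzene-1,3-dicarbaldehyde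
Conditions: NBS, MeCN, rt to 50 °C
Reagents that add atoms: N-bromosuccinimide O=C1CCC(=O)N1Br
Why: Electrophilic aromatic bromination at the only free position, which is ortho, ortho and para to the three methoxy groups and meta to both formyl groups.

Step 9
Reactants: 19 5-bromo-2,4,6-trimethoxybenzene-1,3-dicarbaldehyde
Product: 20 2,2′-(5-bromo-2,4,6-trimethoxy-1,3-phenylene)bis(1,3-dioxolane)
Conditions: HOCH2CH2OH, TsOH·H2O (cat.), toluene, reflux, Dean–Stark
Reagents that add atoms: ethane-1,2-diol OCCO
Why: Acid-catalysed acetal formation with azeotropic removal of water; the dioxolanes make ring B compatible with Grignard formation and are released again by the acid of step 12.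

Step 10
Reactants: 16 (4S,5S)-4,5-dicyclohexyl-2-[(2S)-1-[2,4-dimethoxy-6-(methoxymethoxy)-3-(3-methylbut-1-yn-1-yl)phenyl]-3-methylbutan-2-yl]-1,3,2-dioxaborolane; 12 dichloromethane; 20 2,2′-(5-bromo-2,4,6-trimethoxy-1,3-phenylene)bis(1,3-dioxolane)
Product: 23 (4S,5S)-2-[(1S,2R)-1-[3,5-bis(1,3-dioxolan-2-yl)-2,4,6-trimethoxyphenyl]-2-{[2,4-dimethoxy-6-(methoxymethoxy)-3-(3-methylbut-1-yn-1-yl)phenyl]methyl}-3-methylbutyl]-4,5-dicyclohexyl-1,3,2-dioxaborolane, via chloro boronate 21 (not isolated), via aryl Grignard reagent 22 (not isolated)
Conditions: 12, n-BuLi, THF, −100 °C; 16; ZnCl2, −100 °C to rt; then 22 (from 20, Mg, LiCl, THF, 40 °C), −78 °C to rt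
Reagents that add atoms: none
Why: Second Matteson homologation: the carbenoid 14, made again in the flask from 12 and n-BuLi as in step 6, inserts C2 between C3 and boron with retention at the migrating C3, the diol again selecting the chloride that leaves to give the (1R)-chloride 21. Ring B then migrates from boron to C2 with inversion and forms C2–C1′; C3 keeps its geometry, and its descriptor changes only because the priorities of its neighbours change.

Step 11
Reactants: 23 (4S,5S)-2-[(1S,2R)-1-[3,5-bis(1,3-dioxolan-2-yl)-2,4,6-trimethoxyphenyl]-2-{[2,4-dimethoxy-6-(methoxymethoxy)-3-(3-methylbut-1-yn-1-yl)phenyl]methyl}-3-methylbutyl]-4,5-dicyclohexyl-1,3,2-dioxaborolane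
Product: 24 (1S,2S)-1-[3,5-bis(1,3-dioxolan-2-yl)-2,4,6-trimethoxyphenyl]-2-{[2,4-dimethoxy-6-(methoxymethoxy)-3-(3-methylbut-1-yn-1-yl)phenyl]methyl}-3-methylbutan-1-ol
Conditions: H2O2, NaOH, THF/H2O, 0 °C to rt
Reagents that add atoms: hydrogen peroxide OO
Why: Oxidation of the C–B bond by hydroperoxide, with migration of C2 from boron to oxygen and retention, gives the (1S)-carbinol and releases diol 7 for recovery; alkyne, acetals and MOM ether are inert to alkaline peroxide.

Step 12
Reactants: 24 (1S,2S)-1-[3,5-bis(1,3-dioxolan-2-yl)-2,4,6-trimethoxyphenyl]-2-{[2,4-dimethoxy-6-(methoxymethoxy)-3-(3-methylbut-1-yn-1-yl)phenyl]methyl}-3-methylbutan-1-ol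
Product: 25 5-[(2R,3S)-5,7-dimethoxy-6-(3-methylbut-1-yn-1-yl)-3-(propan-2-yl)-3,4-dihydro-2H-chromen-2-yl]-2,4,6-trimethoxybenzene-1,3-dicarbaldehyde
Conditions: HCl (2 M aq), MeOH/THF, 45 °C
Reagents that add atoms: water O
Why: Acid cleaves the MOM ether and both dioxolanes and ionises the benzylic alcohol; the C8a oxygen captures C2 in a six-membered closure (dehydrative etherification of the kind used to close flavans). The chair-like transition state with ring B and isopropyl equatorial gives the 2,3-trans isomer, which is also the thermodynamic product of reversible ionisation and the product of invertive displacement of the (S)-carbinol, so (2R) is expected by every pathway. Any hydration of the alkyne at this stage only anticipates step 13.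

Step 13
Reactants: 25 5-[(2R,3S)-5,7-dimethoxy-6-(3-methylbut-1-yn-1-yl)-3-(propan-2-yl)-3,4-dihydro-2H-chromen-2-yl]-2,4,6-trimethoxybenzene-1,3-dicarbaldehyde
Product: 26 5-[(2R,3S)-5,7-dimethoxy-6-(3-methylbutanoyl)-3-(propan-2-yl)-3,4-dihydro-2H-chromen-2-yl]-2,4,6-trimethoxybenzene-1,3-dicarbaldehyde
Conditions: TfOH (cat.), CF3CH2OH/H2O, 70 °C
Reagents that add atoms: water O
Why: Brønsted-acid Markovnikov hydration: protonation at the alkyne carbon remote from ring A gives a vinyl cation stabilised by the three oxygen donors of that ring, so water adds at the ring-bound carbon and the enol tautomerises to the aryl ketone. The flanking methoxy oxygens cannot reach the cationic carbon, and any reversible ionisation at C2 returns to the trans chroman.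

Step 14
Reactants: 26 5-[(2R,3S)-5,7-dimethoxy-6-(3-methylbutanoyl)-3-(propan-2-yl)-3,4-dihydro-2H-chromen-2-yl]-2,4,6-trimethoxybenzene-1,3-dicarbaldehyde
Product: 27 5-[(2R,3S)-5,7-dihydroxy-6-(3-methylbutanoyl)-3-(propan-2-yl)-3,4-dihydro-2H-chromen-2-yl]-2,4,6-trihydroxybenzene-1,3-dicarbaldehyde
Conditions: BBr3 (excess), CH2Cl2, −78 °C to rt; then H2O
Reagents that add atoms: none
Why: Lewis-acid O-demethylation: all five methyl ethers lie ortho to a carbonyl group that helps bring boron to the ether oxygen, and bromide removes methyl as bromomethane. BBr3 is preferred to BCl3 because each carbonyl can chelate only one neighbouring oxygen at a time and complete cleavage is required. Complexation of the formyl groups makes ring B electron-poor, which should protect the C2–O1 bond, and any reversible opening recloses to the trans isomer.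

## Compound list

1 | 2-bromo-1,3-dimethoxybenzene | COc1cccc(OC)c1Br | starting material
2 | 2-(4-bromo-3,5-dimethoxyphenyl)-4,4,5,5-tetramethyl-1,3,2-dioxaborolane | COc1cc(B2OC(C)(C)C(C)(C)O2)cc(OC)c1Br | intermediate
3 | 4-bromo-3,5-dimethoxyphenol | COc1cc(O)cc(OC)c1Br | intermediate
4 | 2-bromo-1,3-dimethoxy-5-(methoxymethoxy)benzene | COCOc1cc(OC)c(Br)c(OC)c1 | intermediate
5 | 3-methylbut-1-yne | CC(C)C#C | starting material
6 | 1,3-dimethoxy-5-(methoxymethoxy)-2-(3-methylbut-1-yn-1-yl)benzene | CC(C)C#Cc1c(OC)cc(OCOC)cc1OC | intermediate
7 | (1S,2S)-1,2-dicyclohexylethane-1,2-diol | O[C@@H](C1CCCCC1)[C@H](C1CCCCC1)O | starting material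
8 | diisopropyl (bromomethyl)boronate | BrCB(OC(C)C)OC(C)C | intermediate
9 | (4S,5S)-2-(bromomethyl)-4,5-dicyclohexyl-1,3,2-dioxaborolane | BrCB1O[C@@H](C2CCCCC2)[C@H](C2CCCCC2)O1 | intermediate
10 | [2,4-dimethoxy-6-(methoxymethoxy)-3-(3-methylbut-1-yn-1-yl)phenyl]lithium | CC(C)C#Cc1c(OC)cc(OCOC)c([Li])c1OC | intermediate
11 | (4S,5S)-4,5-dicyclohexyl-2-{[2,4-dimethoxy-6-(methoxymethoxy)-3-(3-methylbut-1-yn-1-yl)phenyl]methyl}-1,3,2-dioxaborolane | CC(C)C#Cc1c(OC)cc(OCOC)c(c1OC)CB1O[C@@H](C2CCCCC2)[C@H](C2CCCCC2)O1 | intermediate
12 | dichloromethane | ClCCl | starting material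
13 | isopropylmagnesium bromide | CC(C)[Mg]Br | starting material
14 | (dichloromethyl)lithium | [Li]C(Cl)Cl | intermediate
15 | (4S,5S)-2-[(1R)-1-chloro-2-[2,4-dimethoxy-6-(methoxymethoxy)-3-(3-methylbut-1-yn-1-yl)phenyl]ethyl]-4,5-dicyclohexyl-1,3,2-dioxaborolane | CC(C)C#Cc1c(OC)cc(OCOC)c(c1OC)C[C@H](Cl)B1O[C@@H](C2CCCCC2)[C@H](C2CCCCC2)O1 | intermediate
16 | (4S,5S)-4,5-dicyclohexyl-2-[(2S)-1-[2,4-dimethoxy-6-(methoxymethoxy)-3-(3-methylbut-1-yn-1-yl)phenyl]-3-methylbutan-2-yl]-1,3,2-dioxaborolane | CC(C)C#Cc1c(OC)cc(OCOC)c(c1OC)C[C@@H](C(C)C)B1O[C@@H](C2CCCCC2)[C@H](C2CCCCC2)O1 | intermediate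
17 | 1,3,5-trimethoxybenzene | COc1cc(OC)cc(OC)c1 | starting material
18 | 2,4,6-trimethoxybenzene-1,3-dicarbaldehyde | COc1cc(OC)c(C=O)c(OC)c1C=O | intermediate
19 | 5-bromo-2,4,6-trimethoxybenzene-1,3-dicarbaldehyde | COc1c(Br)c(OC)c(C=O)c(OC)c1C=O | intermediate
20 | 2,2′-(5-bromo-2,4,6-trimethoxy-1,3-phenylene)bis(1,3-dioxolane) | COc1c(Br)c(OC)c(C2OCCO2)c(OC)c1C1OCCO1 | intermediate
21 | (4S,5S)-2-[(1R,2S)-1-chloro-2-{[2,4-dimethoxy-6-(methoxymethoxy)-3-(3-methylbut-1-yn-1-yl)phenyl]methyl}-3-methylbutyl]-4,5-dicyclohexyl-1,3,2-dioxaborolane | CC(C)C#Cc1c(OC)cc(OCOC)c(c1OC)C[C@@H](C(C)C)[C@H](Cl)B1O[C@@H](C2CCCCC2)[C@H](C2CCCCC2)O1 | intermediate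
22 | [3,5-bis(1,3-dioxolan-2-yl)-2,4,6-trimethoxyphenyl]magnesium bromide | COc1c([Mg]Br)c(OC)c(C2OCCO2)c(OC)c1C1OCCO1 | intermediate
23 | (4S,5S)-2-[(1S,2R)-1-[3,5-bis(1,3-dioxolan-2-yl)-2,4,6-trimethoxyphenyl]-2-{[2,4-dimethoxy-6-(methoxymethoxy)-3-(3-methylbut-1-yn-1-yl)phenyl]methyl}-3-methylbutyl]-4,5-dicyclohexyl-1,3,2-dioxaborolane | CC(C)C#Cc1c(OC)cc(OCOC)c(c1OC)C[C@@H](C(C)C)[C@@H](c1c(OC)c(C2OCCO2)c(OC)c(C2OCCO2)c1OC)B1O[C@@H](C2CCCCC2)[C@H](C2CCCCC2)O1 | intermediate
24 | (1S,2S)-1-[3,5-bis(1,3-dioxolan-2-yl)-2,4,6-trimethoxyphenyl]-2-{[2,4-dimethoxy-6-(methoxymethoxy)-3-(3-methylbut-1-yn-1-yl)phenyl]methyl}-3-methylbutan-1-ol | CC(C)C#Cc1c(OC)cc(OCOC)c(c1OC)C[C@@H](C(C)C)[C@H](O)c1c(OC)c(C2OCCO2)c(OC)c(C2OCCO2)c1OC | intermediate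
25 | 5-[(2R,3S)-5,7-dimethoxy-6-(3-methylbut-1-yn-1-yl)-3-(propan-2-yl)-3,4-dihydro-2H-chromen-2-yl]-2,4,6-trimethoxybenzene-1,3-dicarbaldehyde | CC(C)C#Cc1c(OC)cc2c(c1OC)C[C@@H](C(C)C)[C@H](c1c(OC)c(C=O)c(OC)c(C=O)c1OC)O2 | intermediate
26 | 5-[(2R,3S)-5,7-dimethoxy-6-(3-methylbutanoyl)-3-(propan-2-yl)-3,4-dihydro-2H-chromen-2-yl]-2,4,6-trimethoxybenzene-1,3-dicarbaldehyde | CC(C)CC(=O)c1c(OC)cc2c(c1OC)C[C@@H](C(C)C)[C@H](c1c(OC)c(C=O)c(OC)c(C=O)c1OC)O2 | intermediate
27 | 5-[(2R,3S)-5,7-dihydroxy-6-(3-methylbutanoyl)-3-(propan-2-yl)-3,4-dihydro-2H-chromen-2-yl]-2,4,6-trihydroxybenzene-1,3-dicarbaldehyde | CC(C)CC(=O)c1c(O)cc2c(c1O)C[C@@H](C(C)C)[C@H](c1c(O)c(C=O)c(O)c(C=O)c1O)O2 | target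

## Step count and least certain steps

Total: 14 steps. Longest linear sequence: 10 steps (1, 2, 3, 5, 6, 10, 11, 12, 13, 14, starting from compound 1). The key-step precursor 11 is reached in four linear steps plus one step for reagent 9; ring B (steps 7 to 9) is a three-step branch.

**Step 6 (key step).** The second migration may be slow, because a secondary Grignard reagent has to add to the crowded chloro boronate. Hydride transfer from the β-hydrogens of 13 could then compete with alkyl transfer, and free chloride could epimerise 15 before it is displaced. The sense of induction of the diol also has to be confirmed. The fallback sets out from 11 and returns at 16, and it moves the stereocontrol from the diol to a chiral diamine. 2-Methylpropyl 2,4,6-triisopropylbenzoate F1, made from 2-methylpropan-1-ol and the acid chloride, would be deprotonated with s-BuLi and (−)-sparteine in Et2O at −78 °C to the configurationally stable (1S)-1-lithio-2-methylpropyl 2,4,6-triisopropylbenzoate F2. F2 would add to boron of 11 with retention, and on warming (with MgBr2 in MeOH if needed) the benzylic group would migrate with inversion as the benzoate leaves, giving 16. The (−)-enantiomer of the diamine is assigned by the retention–inversion model and would be exchanged for the (+)-enantiomer if the sense proved opposite.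

**Step 10.** Borate formation between the branched chloro boronate 21 and a Grignard reagent flanked by two methoxy groups may be too slow. Epimerisation of 21 by chloride, elimination, or simple recovery of unreacted material could then take over. The fallback sets out from 16 and returns at 25, and it replaces aryl migration on boron by carbonyl addition. 16 would be homologated to 21 as in the route, and 21 would be oxidised with H2O2 at pH 8 to 9 to (2S)-2-{[2,4-dimethoxy-6-(methoxymethoxy)-3-(3-methylbut-1-yn-1-yl)phenyl]methyl}-3-methylbutanal F3. In F3 the C3 hydrogen lies α to a formyl group, so the aldehyde would be carried on at once and cold to limit enolisation. [3,5-Bis(1,3-dioxolan-2-yl)-2,4,6-trimethoxyphenyl]lithium F4 (from 20 and n-BuLi, THF, −78 °C) would add to F3 to give 24 together with its (1R,2S)-epimer F5. Both ionise to the same benzylic cation under the conditions of step 12 and should converge on 25; C2 would then rest on the trans preference of the closure alone.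

**Step 14.** Cleavage may stop at partly methylated stages, because each carbonyl can assist only one neighbouring ether at a time, and the Lewis acid may open the pyran ring at C2–O1. The fallback sets out from 26 and returns at 27 by nucleophilic instead of electrophilic demethylation: NaSEt in DMF at 100 to 120 °C would attack the methyl carbons in SN2 fashion, each aryloxide leaving group being stabilised by an ortho or para carbonyl as in a vinylogous ester. The pyran ring is not activated under these conditions. The fallback makes no new isolated compound (F0).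

**Step 5.** During metalation n-BuLi may add across the alkyne, guided by the neighbouring methoxy groups, or remove the propargylic hydrogen. The crowded aryl group may also be slow to migrate from the borate, so that 6 is returned on work-up. The fallback sets out from 6 and returns at 11, and it reverses the roles of the partners. Aryllithium 10 would be quenched with B(OiPr)3 to diisopropyl [2,4-dimethoxy-6-(methoxymethoxy)-3-(3-methylbut-1-yn-1-yl)phenyl]boronate F6, which would be exchanged with diol 7 to (4S,5S)-4,5-dicyclohexyl-2-[2,4-dimethoxy-6-(methoxymethoxy)-3-(3-methylbut-1-yn-1-yl)phenyl]-1,3,2-dioxaborolane F7. (Chloromethyl)lithium, made in the flask from BrCH2Cl and n-BuLi at −78 °C, would then insert the methylene group into the aryl–boron bond to give 11. If the metalation itself is at fault, a hindered lithium amide in place of n-BuLi would avoid addition to the alkyne.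

**Step 13.** Protonation of the alkyne may be slow at the hindered ring, and hot acid may reopen the pyran ring or attack the formyl groups before hydration is complete. The fallback sets out from 25 and returns at 26 by π-acid catalysis instead of protonation: chloro[1,3-bis(2,6-diisopropylphenyl)imidazol-2-ylidene]gold, (IPr)AuCl, with AgSbF6 in dioxane/H2O at 80 °C would activate the alkyne on monovalent gold under almost neutral conditions, and water should again add at the ring-bound carbon. The fallback makes no new isolated compound (F0).

## Further compounds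

F1 | step 6 | 2-methylpropyl 2,4,6-tri(propan-2-yl)benzoate | CC(C)COC(=O)c1c(C(C)C)cc(C(C)C)cc1C(C)C
F2 | step 6 | (1S)-1-lithio-2-methylpropyl 2,4,6-tri(propan-2-yl)benzoate | CC(C)[C@H]([Li])OC(=O)c1c(C(C)C)cc(C(C)C)cc1C(C)C
F3 | step 10 | (2S)-2-{[2,4-dimethoxy-6-(methoxymethoxy)-3-(3-methylbut-1-yn-1-yl)phenyl]methyl}-3-methylbutanal | CC(C)C#Cc1c(OC)cc(OCOC)c(c1OC)C[C@@H](C(C)C)C=O
F4 | step 10 | [3,5-bis(1,3-dioxolan-2-yl)-2,4,6-trimethoxyphenyl]lithium | COc1c([Li])c(OC)c(C2OCCO2)c(OC)c1C1OCCO1
F5 | step 10 | (1R,2S)-1-[3,5-bis(1,3-dioxolan-2-yl)-2,4,6-trimethoxyphenyl]-2-{[2,4-dimethoxy-6-(methoxymethoxy)-3-(3-methylbut-1-yn-1-yl)phenyl]methyl}-3-methylbutan-1-ol | CC(C)C#Cc1c(OC)cc(OCOC)c(c1OC)C[C@@H](C(C)C)[C@@H](O)c1c(OC)c(C2OCCO2)c(OC)c(C2OCCO2)c1OC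
F0 | step 14 | none | none
F6 | step 5 | diisopropyl [2,4-dimethoxy-6-(methoxymethoxy)-3-(3-methylbut-1-yn-1-yl)phenyl]boronate | CC(C)C#Cc1c(OC)cc(OCOC)c(c1OC)B(OC(C)C)OC(C)C
F7 | step 5 | (4S,5S)-4,5-dicyclohexyl-2-[2,4-dimethoxy-6-(methoxymethoxy)-3-(3-methylbut-1-yn-1-yl)phenyl]-1,3,2-dioxaborolane | CC(C)C#Cc1c(OC)cc(OCOC)c(c1OC)B1O[C@@H](C2CCCCC2)[C@H](C2CCCCC2)O1
F0 | step 13 | none | none
A1 | alternative 1 | 5-[(2R,3S)-5,7-dimethoxy-6-(3-methylbutanoyl)-3-(propan-2-yl)-3,4-dihydro-2H-chromen-2-yl]-2,4,6-trimethoxybenzene-1,3-dicarbaldehyde | CC(C)CC(=O)c1c(OC)cc2c(c1OC)C[C@@H](C(C)C)[C@H](c1c(OC)c(C=O)c(OC)c(C=O)c1OC)O2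
A2 | alternative 1 | 5-[(1E)-2-{[6-hydroxy-2,4-dimethoxy-3-(3-methylbutanoyl)phenyl]methyl}-3-methylbut-1-en-1-yl]-2,4,6-trimethoxybenzene-1,3-dicarbaldehyde | CC(C)CC(=O)c1c(OC)cc(O)c(c1OC)C/C(C(C)C)=C\c1c(OC)c(C=O)c(OC)c(C=O)c1OC
A3 | alternative 2 | (2R,3S)-2-[3,5-bis(1,3-dioxolan-2-yl)-2,4,6-trimethoxyphenyl]-5,7-dimethoxy-6-(3-methylbut-1-yn-1-yl)-3-(propan-2-yl)-2,3-dihydro-4H-chromen-4-one | CC(C)C#Cc1c(OC)cc2c(c1OC)C(=O)[C@@H](C(C)C)[C@H](c1c(OC)c(C3OCCO3)c(OC)c(C3OCCO3)c1OC)O2
A4 | alternative 2 | methyl (2S,3R)-3-[3,5-bis(1,3-dioxolan-2-yl)-2,4,6-trimethoxyphenyl]-3-hydroxy-2-(propan-2-yl)propanoate | COC(=O)[C@@H](C(C)C)[C@@H](O)c1c(OC)c(C2OCCO2)c(OC)c(C2OCCO2)c1OC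
A5 | alternative 2 | 2,4-dimethoxy-3-(3-methylbut-1-yn-1-yl)-6-(trimethylsilyl)phenyl trifluoromethanesulfonate | CC(C)C#Cc1c(OC)cc([Si](C)(C)C)c(OS(=O)(=O)C(F)(F)F)c1OC
A6 | alternative 3 | 5-[(2R,3S)-5,7-dimethoxy-6-(3-methylbutanoyl)-3-(propan-2-yl)-3,4-dihydro-2H-chromen-2-yl]-2,4,6-trihydroxybenzene-1,3-dicarbaldehyde | CC(C)CC(=O)c1c(OC)cc2c(c1OC)C[C@@H](C(C)C)[C@H](c1c(O)c(C=O)c(O)c(C=O)c1O)O2
A7 | alternative 3 | 1-[(3S)-2-hydroxy-5,7-dimethoxy-3-(propan-2-yl)-3,4-dihydro-2H-chromen-6-yl]-3-methylbutan-1-one | CC(C)CC(=O)c1c(OC)cc2c(c1OC)C[C@@H](C(C)C)C(O)O2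
A8 | alternative 3 | 2,4,6-trihydroxybenzene-1,3-dicarbaldehyde | O=Cc1c(O)cc(O)c(C=O)c1O
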